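**Plan**

1. Locants: ring C1 (angelate), C2 (side chain), C4 (OH), C5 (Me); chain C2′ (Me), C4′ (OAc). Retrosynthesis removes the C4 carbinol hydrogen (ketone), the angelate, turns C4=O back into C4–NO2 and C1–OH back into C1=O, then cuts the ring at C2–C3 and C5–C6.
2. Enabling feature: the ring is a 1,4-dioxygenated cyclohexane in which each oxygen-bearing carbon (C1, C4) lies between the two carbons to be joined. C6–C1(=O)–C2 is therefore a ketone α,α′-dinucleophile and C5–C4(NO2)–C3 a 2-nitroallyl 1,3-dielectrophile, the nitro group being the latent C4 carbonyl.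
3. Forward: the complete side chain is made first as methyl ketone 7 (four steps from (R)-monomethyl 3-methylglutarate) and nitroallyl acetate 11 in three steps from 1-nitropropan-2-ol. One amine-catalysed Michael/elimination/Michael cascade joins them and closes the only ring; four redox and acylation steps finish.
4. Stereochemistry: C2′ is bought; C4′ and C1 come from CBS reductions; C5 is set by the amine–thiourea catalyst and relayed in the same flask to C2 and C4 (all-equatorial); the C4 carbinol comes from equatorial hydride attack beside the C5 methyl; the angelate geometry comes from angelic acid.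

Key step: step 8

Remark: the senses of induction (amine–thiourea catalyst, CBS reagent) are assigned from their standard models; the antipode of a controller would be taken if one proved reversed.

**Route**

Step 1
Reactants: 1 (3R)-5-methoxy-3-methyl-5-oxopentanoic acid [(R)-monomethyl 3-methylglutarate]
Product: 3 methyl (3R)-3,7-dimethyl-5-oxooct-6-enoate, via acid chloride 2 (not isolated)
Conditions: (COCl)2, DMF (cat.), CH2Cl2, 0 °C to rt; evaporate; Me2C=CHMgBr (1.05 equiv), CuI (5 mol%), THF, −78 °C
Reagents that add atoms: 2-methylprop-1-en-1-ylmagnesium bromide, CC(C)=C[Mg]Br; oxalyl chloride, O=C(Cl)C(=O)Cl (chlorine of intermediate 2 only)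
Why: Copper-catalysed acylation of an alkenyl Grignard reagent by an acid chloride stops at the ketone at −78 °C and leaves the methyl ester and the remote stereocentre untouched.

Step 2
Reactants: 3 methyl (3R)-3,7-dimethyl-5-oxooct-6-enoate
Product: 5 (4R,6R)-4-methyl-6-(2-methylprop-1-en-1-yl)oxan-2-one, via hydroxy ester 4 (not isolated)
Conditions: (S)-Me-CBS oxazaborolidine (10 mol%), BH3·SMe2 (0.7 equiv), THF, −30 °C; MeOH quench; then PPTS (cat.), toluene, 50 °C
Reagents that add atoms: none
Why: Corey–Bakshi–Shibata reduction with the alkenyl group as the large substituent should give the (R)-allylic alcohol, and lactonisation of the δ-hydroxy ester to the cis (diequatorial) lactone allows the minor trans diastereomer to be removed.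

Step 3
Reactants: 5 (4R,6R)-4-methyl-6-(2-methylprop-1-en-1-yl)oxan-2-one
Product: 6 (4R,6R)-6-hydroxy-4,8-dimethylnon-7-en-2-one
Conditions: MeLi (1.05 equiv), THF, −78 °C; aq NH4Cl
Reagents that add atoms: methyllithium, [Li]C
Why: Single addition of an organolithium to a δ-lactone, whose tetrahedral lithium lactolate is stable at −78 °C and releases the hydroxy methyl ketone only on work-up.

Step 4
Reactants: 6 (4R,6R)-6-hydroxy-4,8-dimethylnon-7-en-2-one
Product: 7 (4R,6R)-2,6-dimethyl-8-oxonon-2-en-4-yl acetate
Conditions: Ac2O, Et3N, DMAP (cat.), CH2Cl2, 0 °C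
Reagents that add atoms: acetic anhydride, CC(=O)OC(C)=O
Why: DMAP-catalysed acetylation of the secondary allylic alcohol of the open keto form, with no stereocentre touched.

Step 5
Reactants: 8 1-nitropropan-2-ol (racemic)
Product: 9 (E)-1-nitroprop-1-ene
Conditions: MsCl, Et3N (2.2 equiv), CH2Cl2, −10 °C; used as a solution
Reagents that add atoms: none
Why: Mesylation and E1cB elimination of a β-nitro alcohol (dehydration of a Henry adduct) should give the conjugated (E)-nitroalkene.

Step 6
Reactants: 9 (E)-1-nitroprop-1-ene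
Product: 10 (E)-2-nitrobut-2-en-1-ol
Conditions: aq HCHO (37%), imidazole (1 equiv), anthranilic acid (10 mol%), THF, rt
Reagents that add atoms: formaldehyde, C=O
Why: Morita–Baylis–Hillman hydroxymethylation of a nitroalkene, in which imidazole adds reversibly to the β-carbon, the nitronate traps formaldehyde and elimination returns the alkene with methyl trans to nitro.

Step 7
Reactants: 10 (E)-2-nitrobut-2-en-1-ol
Product: 11 (E)-2-nitrobut-2-en-1-yl acetate
Conditions: Ac2O, H2SO4 (cat.), CH2Cl2, 0 °C
Reagents that add atoms: acetic anhydride, CC(=O)OC(C)=O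
Why: Acid-catalysed acetylation avoids nucleophilic amines, which would attack the nitroallyl system in the SN2′ sense.

Step 8
Reactants: 7 (4R,6R)-2,6-dimethyl-8-oxonon-2-en-4-yl acetate; 11 (E)-2-nitrobut-2-en-1-yl acetate
Product: 13 (4R,6R)-2-methyl-6-[(1S,4S,5S)-4-methyl-5-nitro-2-oxocyclohexyl]hept-2-en-4-yl acetate, via nitroalkene 12 (not isolated)
Conditions: 1-[3,5-bis(trifluoromethyl)phenyl]-3-[(2S)-pyrrolidin-2-ylmethyl]thiourea (20 mol%), PhCO2H (20 mol%), 11 (1.3 equiv), toluene (0.1 M), 0 °C to rt; then Et3N (0.3 equiv), rt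
Reagents that add atoms: none
Why: The secondary-amine catalyst condenses with 7 on the methyl side and this enamine adds to the methyl-bearing alkene carbon of 11 held by the thiourea; the nitronate expels acetate (net SN2′) to give 12, whose internal enamine carbon then attacks the new CH2=C(NO2) terminus, so that C5–C6 and then C2–C3 form in one flask. The closest known reaction type is the enamine/2-nitroallyl ester [3+3] carbocyclisation to 4-nitrocyclohexanones, including its amine–thiourea-catalysed asymmetric form with cyclic ketones. The single ring closes in the 6-endo-trig mode through a chair-like transition state. C5 is set by the catalyst (enamine face and hydrogen-bonded nitroalkene face, as in additions of ketones to (E)-nitroalkenes), while C2 (α to the ketone) and C4 (α to nitro) are epimerisable and should settle, with Et3N, in the all-equatorial arrangement dictated by C5. The step needs first attack from the methyl carbon and ring closure faster than a second intermolecular addition; the β-branch next to the internal α-carbon of 7, the impossibility of a four-membered closure from the other α-carbon, and moderate dilution secure these.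

Step 9
Reactants: 13 (4R,6R)-2-methyl-6-[(1S,4S,5S)-4-methyl-5-nitro-2-oxocyclohexyl]hept-2-en-4-yl acetate
Product: 14 (4R,6R)-6-[(1S,2R,4S,5S)-2-hydroxy-4-methyl-5-nitrocyclohexyl]-2-methylhept-2-en-4-yl acetate
Conditions: (S)-Me-CBS oxazaborolidine (20 mol%), catecholborane (1.5 equiv), toluene, −78 to −40 °C
Reagents that add atoms: none
Why: Corey–Bakshi–Shibata reduction with the branched ring carbon C2 as the large and the C6 methylene as the small substituent should give the (1R) equatorial alcohol trans to the side chain, while nitro, acetate and alkene are inert to catecholborane at low temperature.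

Step 10
Reactants: 14 (4R,6R)-6-[(1S,2R,4S,5S)-2-hydroxy-4-methyl-5-nitrocyclohexyl]-2-methylhept-2-en-4-yl acetate
Product: 16 (4R,6R)-6-[(1S,2R,4S)-2-hydroxy-4-methyl-5-oxocyclohexyl]-2-methylhept-2-en-4-yl acetate, via potassium nitronate 15 (not isolated)
Conditions: t-BuOK (1.05 equiv), THF, 0 °C; then aq TiCl3 (4 equiv), NH4OAc buffer (pH 5–6), 0 °C to rt
Reagents that add atoms: water, O
Why: Reductive Nef reaction, in which trivalent titanium reduces the nitronate to the imine and the buffer hydrolyses it to the ketone without touching alkene or acetate; the C5 methyl stays equatorial because it is now epimerisable and already in the stable position.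

Step 11
Reactants: 16 (4R,6R)-6-[(1S,2R,4S)-2-hydroxy-4-methyl-5-oxocyclohexyl]-2-methylhept-2-en-4-yl acetate
Product: 17 (1R,2S,5S)-2-[(2R,4R)-4-(acetyloxy)-6-methylhept-5-en-2-yl]-5-methyl-4-oxocyclohexyl (2Z)-2-methylbut-2-enoate
Conditions: angelic acid (3 equiv), 2,4,6-Cl3C6H2COCl (3 equiv), Et3N (3 equiv), toluene, rt; then 16, toluene, 80 °C
Reagents that add atoms: angelic acid [(2Z)-2-methylbut-2-enoic acid], C/C=C(/C)C(=O)O
Why: Yamaguchi-type mixed-anhydride acylation, used without nucleophilic catalyst or free base, is the established way to esterify hindered secondary alcohols with angelic acid without Z-to-E isomerisation.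

Step 12
Reactants: 17 (1R,2S,5S)-2-[(2R,4R)-4-(acetyloxy)-6-methylhept-5-en-2-yl]-5-methyl-4-oxocyclohexyl (2Z)-2-methylbut-2-enoate
Product: 18 (1R,2S,4R,5S)-2-[(2R,4R)-4-(acetyloxy)-6-methylhept-5-en-2-yl]-4-hydroxy-5-methylcyclohexyl (2Z)-2-methylbut-2-enoate
Conditions: LiBH(s-Bu)3 (1.1 equiv), THF, −78 °C; aq NH4Cl
Reagents that add atoms: none
Why: The bulky trialkylborohydride should attack the C4 ketone from the equatorial direction and give the axial alcohol cis to the equatorial C5 methyl, the two esters being inert at −78 °C.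

**Compound list**

1 | (3R)-5-methoxy-3-methyl-5-oxopentanoic acid | COC(=O)C[C@H](C)CC(=O)O | starting material
2 | methyl (3S)-5-chloro-3-methyl-5-oxopentanoate | COC(=O)C[C@H](C)CC(=O)Cl | intermediate
3 | methyl (3R)-3,7-dimethyl-5-oxooct-6-enoate | COC(=O)C[C@H](C)CC(=O)C=C(C)C | intermediate
4 | methyl (3R,5R)-5-hydroxy-3,7-dimethyloct-6-enoate | COC(=O)C[C@H](C)C[C@H](C=C(C)C)O | intermediate
5 | (4R,6R)-4-methyl-6-(2-methylprop-1-en-1-yl)oxan-2-one | O=C1C[C@H](C)C[C@H](C=C(C)C)O1 | intermediate
6 | (4R,6R)-6-hydroxy-4,8-dimethylnon-7-en-2-one | CC(=O)C[C@H](C)C[C@H](C=C(C)C)O | intermediate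
7 | (4R,6R)-2,6-dimethyl-8-oxonon-2-en-4-yl acetate | CC(=O)C[C@H](C)C[C@H](C=C(C)C)OC(C)=O | intermediate
8 | 1-nitropropan-2-ol | CC(O)C[N+](=O)[O-] | starting material
9 | (E)-1-nitroprop-1-ene | C/C=C/[N+](=O)[O-] | intermediate
10 | (E)-2-nitrobut-2-en-1-ol | C/C=C(\CO)[N+](=O)[O-] | intermediate
11 | (E)-2-nitrobut-2-en-1-yl acetate | C/C=C(\COC(C)=O)[N+](=O)[O-] | intermediate
12 | (4R,6R,10S)-2,6,10-trimethyl-11-nitro-8-oxododeca-2,11-dien-4-yl acetate | C=C([N+](=O)[O-])[C@@H](C)CC(=O)C[C@H](C)C[C@H](C=C(C)C)OC(C)=O | intermediate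
13 | (4R,6R)-2-methyl-6-[(1S,4S,5S)-4-methyl-5-nitro-2-oxocyclohexyl]hept-2-en-4-yl acetate | O=C1C[C@H](C)[C@@H]([N+](=O)[O-])C[C@H]1[C@H](C)C[C@H](C=C(C)C)OC(C)=O | intermediate
14 | (4R,6R)-6-[(1S,2R,4S,5S)-2-hydroxy-4-methyl-5-nitrocyclohexyl]-2-methylhept-2-en-4-yl acetate | O[C@@H]1C[C@H](C)[C@@H]([N+](=O)[O-])C[C@H]1[C@H](C)C[C@H](C=C(C)C)OC(C)=O | intermediate
15 | potassium nitronate of 14 | O[C@@H]1C[C@H](C)C(=[N+]([O-])[O-])C[C@H]1[C@H](C)C[C@H](C=C(C)C)OC(C)=O.[K+] | intermediate
16 | (4R,6R)-6-[(1S,2R,4S)-2-hydroxy-4-methyl-5-oxocyclohexyl]-2-methylhept-2-en-4-yl acetate | O[C@@H]1C[C@H](C)C(=O)C[C@H]1[C@H](C)C[C@H](C=C(C)C)OC(C)=O | intermediate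
17 | (1R,2S,5S)-2-[(2R,4R)-4-(acetyloxy)-6-methylhept-5-en-2-yl]-5-methyl-4-oxocyclohexyl (2Z)-2-methylbut-2-enoate | C/C=C(/C)C(=O)O[C@@H]1C[C@H](C)C(=O)C[C@H]1[C@H](C)C[C@H](C=C(C)C)OC(C)=O | intermediate
18 | (1R,2S,4R,5S)-2-[(2R,4R)-4-(acetyloxy)-6-methylhept-5-en-2-yl]-4-hydroxy-5-methylcyclohexyl (2Z)-2-methylbut-2-enoate | C/C=C(/C)C(=O)O[C@@H]1C[C@H](C)[C@H](O)C[C@H]1[C@H](C)C[C@H](C=C(C)C)OC(C)=O | target

**Step count and risks**

Total steps: 12. Longest linear sequence: 9 (steps 1–4 and 8–12).

Step 8. What may go wrong: first attack through the internal enamine, insufficient facial control at C5, or a second intermolecular addition to the nitroallyl intermediate because the ketone cannot be used in excess. The fallback sets out from 6 and separates the two bond formations under auxiliary control. Silylation (Et3SiCl, imidazole) would give (4R,6R)-4,8-dimethyl-6-[(triethylsilyl)oxy]non-7-en-2-one F1. Condensation with 1-amino-2-(methoxymethyl)pyrrolidine (SAMP or RAMP, the enantiomer that leads to the required C5 configuration) would give the hydrazone F2. LiN(i-Pr)2 deprotonates such hydrazones only at the methyl group, and addition of the azaenolate to 11 at −100 °C with loss of acetate would give the nitroallyl hydrazone F3 with C5 set by the auxiliary. Aqueous oxalic acid would cleave the hydrazone and the silyl ether to (3S,7R,9R)-9-hydroxy-3,7,11-trimethyl-2-nitrododeca-1,10-dien-5-one F4. Catalytic pyrrolidine/AcOH would close the ring by intramolecular enamine Michael addition to (2S,4S,5S)-2-[(2R,4R)-4-hydroxy-6-methylhept-5-en-2-yl]-5-methyl-4-nitrocyclohexan-1-one F5. Acetylation (Ac2O, DMAP) brings the route back at 13.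

Step 9. What may go wrong: hydride delivery from the equatorial direction, giving the axial alcohol, or a sluggish catalysed reduction. The fallback sets out from 13 and reaches the carbinol by inversion. LiBH(s-Bu)3 at −78 °C would give the axial alcohol (4R,6R)-6-[(1S,2S,4S,5S)-2-hydroxy-4-methyl-5-nitrocyclohexyl]-2-methylhept-2-en-4-yl acetate F6; the nitro-bearing carbon is re-equilibrated with Et3N, and its configuration is erased in step 10 anyway. Mitsunobu inversion (PPh3, diisopropyl azodicarboxylate, chloroacetic acid) would give the inverted ester (1R,2S,4S,5S)-2-[(2R,4R)-4-(acetyloxy)-6-methylhept-5-en-2-yl]-5-methyl-4-nitrocyclohexyl chloroacetate F7. Thiourea/NaHCO3 in ethanol removes the chloroacetyl group without touching the acetate, and the route comes back at 14.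

Step 10. What may go wrong: stalling at the oxime stage, or loss of the acetate during nitronate formation. The fallback sets out from 14 and goes through an isolated oxime without a strong base. SnCl2/PhSH/Et3N would reduce the secondary nitro group to the oxime (4R,6R)-6-[(1S,2R,4S)-2-hydroxy-5-(hydroxyimino)-4-methylcyclohexyl]-2-methylhept-2-en-4-yl acetate F8. Exchange with aqueous glyoxylic acid at room temperature would release the ketone, and the route comes back at 16.

**Further compounds**

F1 | step 8 | (4R,6R)-4,8-dimethyl-6-[(triethylsilyl)oxy]non-7-en-2-one | CC(=O)C[C@H](C)C[C@H](C=C(C)C)O[Si](CC)(CC)CC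
F2 | step 8 | SAMP or RAMP hydrazone of F1 (auxiliary stereocentre left unspecified in the SMILES of F2 and F3) | CC(=NN1CCCC1COC)C[C@H](C)C[C@H](C=C(C)C)O[Si](CC)(CC)CC
F3 | step 8 | SAMP or RAMP hydrazone of (3S,7R,9R)-3,7,11-trimethyl-2-nitro-9-[(triethylsilyl)oxy]dodeca-1,10-dien-5-one | C=C([N+](=O)[O-])[C@@H](C)CC(=NN1CCCC1COC)C[C@H](C)C[C@H](C=C(C)C)O[Si](CC)(CC)CC
F4 | step 8 | (3S,7R,9R)-9-hydroxy-3,7,11-trimethyl-2-nitrododeca-1,10-dien-5-one | C=C([N+](=O)[O-])[C@@H](C)CC(=O)C[C@H](C)C[C@H](C=C(C)C)O
F5 | step 8 | (2S,4S,5S)-2-[(2R,4R)-4-hydroxy-6-methylhept-5-en-2-yl]-5-methyl-4-nitrocyclohexan-1-one | O=C1C[C@H](C)[C@@H]([N+](=O)[O-])C[C@H]1[C@H](C)C[C@H](C=C(C)C)O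
F6 | step 9 | (4R,6R)-6-[(1S,2S,4S,5S)-2-hydroxy-4-methyl-5-nitrocyclohexyl]-2-methylhept-2-en-4-yl acetate | O[C@H]1C[C@H](C)[C@@H]([N+](=O)[O-])C[C@H]1[C@H](C)C[C@H](C=C(C)C)OC(C)=O
F7 | step 9 | (1R,2S,4S,5S)-2-[(2R,4R)-4-(acetyloxy)-6-methylhept-5-en-2-yl]-5-methyl-4-nitrocyclohexyl chloroacetate | ClCC(=O)O[C@@H]1C[C@H](C)[C@@H]([N+](=O)[O-])C[C@H]1[C@H](C)C[C@H](C=C(C)C)OC(C)=O
F8 | step 10 | (4R,6R)-6-[(1S,2R,4S)-2-hydroxy-5-(hydroxyimino)-4-methylcyclohexyl]-2-methylhept-2-en-4-yl acetate | O[C@@H]1C[C@H](C)C(=NO)C[C@H]1[C@H](C)C[C@H](C=C(C)C)OC(C)=O
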